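**Retrosynthetic overview**
- Last step: O-acylation of the free (E)-5-ylidene tetronic acid with stearoyl chloride; until then the enol OH is carried as an allyl ether.
- The exocyclic C5=C1′ alkene comes from a stereospecific anti-dehydration of a 5,6-erythro aldol. The key C5–C1′ bond is made by an intermolecular aldol of the lithium dienolate of O-allyl 3-methyltetronate with the (S)-α-methyl aldehyde.
- The aldehyde comes from a copper-catalysed coupling of 3-furylmethyl Grignard with an allylic chloride. That chain is built from 8-bromogeranyl acetate and a chiral C4 sulfone made from (R)-3-bromo-2-methylpropan-1-ol, which supplies the only stereocentre.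
- Rings: the butenolide (tetronic acid) ring is the only ring built, in the first step of its branch from ethyl 2-methylacetoacetate; the furan is bought intact as furan-3-ylmethanol.

Assumption: the exocyclic C=C is read exactly as written in the SMILES (side chain cis to C4–O and trans to the ring oxygen, i.e. E), so it is set by a stereospecific elimination and not by equilibration.

**Step 1**
Reactants: 1 ethyl 2-methyl-3-oxobutanoate (ethyl 2-methylacetoacetate)
Product: 3 4-hydroxy-3-methylfuran-2(5H)-one (3-methyltetronic acid), via ethyl 4-bromo-2-methyl-3-oxobutanoate 2 (not isolated)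
Conditions: Br2 (1.0 equiv), CHCl3, 0 °C to rt, 16 h; evaporate; neat, 120 °C, 2 h
Reagents that add atoms: none
Why: Classical tetronic acid synthesis: bromination (HBr-equilibrated to the terminal bromide) followed by thermal lactonisation with loss of bromoethane.

**Step 2**
Reactants: 3 3-methyltetronic acid
Product: 4 3-methyl-4-(prop-2-en-1-yloxy)furan-2(5H)-one
Conditions: allyl alcohol (1.2 equiv), PPh3, DIAD, THF, 0 °C to rt
Reagents that add atoms: prop-2-en-1-ol (allyl alcohol), C=CCO
Why: Mitsunobu O-alkylation of the acidic enol gives the 4-O-allyl vinylogous ester regioselectively, avoiding the C3-allylation seen with allyl halide and base.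

**Step 3**
Reactants: 5 geranyl acetate [(2E)-3,7-dimethylocta-2,6-dien-1-yl acetate]
Product: 6 (2E,6E)-8-hydroxy-3,7-dimethylocta-2,6-dien-1-yl acetate
Conditions: SeO2 (0.1 equiv), t-BuOOH (3 equiv), salicylic acid (0.1 equiv), CH2Cl2, rt, 24–40 h
Reagents that add atoms: tert-butyl hydroperoxide, CC(C)(C)OO (terminal oxidant; the oxygen is passed on by SeO2, O=[Se]=O)
Why: Sharpless SeO2/t-BuOOH allylic oxidation (ene reaction then [2,3]-shift) hydroxylates the (E)-methyl of the distal alkene; the 2,3-alkene is deactivated by the allylic acetate.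

**Step 4**
Reactants: 6 (2E,6E)-8-hydroxy-3,7-dimethylocta-2,6-dien-1-yl acetate
Product: 7 (2E,6E)-8-bromo-3,7-dimethylocta-2,6-dien-1-yl acetate
Conditions: CBr4, PPh3, CH2Cl2, −20 to 0 °C
Reagents that add atoms: tetrabromomethane, BrC(Br)(Br)Br
Why: Appel bromination is an SN2 reaction at the primary allylic carbon, so the alkene geometry and the acetate are kept.

**Step 5**
Reactants: 8 (R)-3-bromo-2-methylpropan-1-ol
Product: 9 [(2R)-3-bromo-2-methylpropoxy](tert-butyl)dimethylsilane
Conditions: TBSCl, imidazole, DMF, rt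
Reagents that add atoms: tert-butylchlorodimethylsilane, CC(C)(C)[Si](C)(C)Cl
Why: Standard silylation of the primary alcohol; the chiral-pool stereocentre, which becomes the only stereocentre of the target, is not touched.

**Step 6**
Reactants: 9 [(2R)-3-bromo-2-methylpropoxy](tert-butyl)dimethylsilane; 10 methyl phenyl sulfone
Product: 11 tert-butyldimethyl{[(2S)-2-methyl-4-(phenylsulfonyl)butyl]oxy}silane
Conditions: 10 (2.5 equiv), n-BuLi (2.4 equiv), THF–DMPU, −78 °C; then 9, −78 °C to rt
Reagents that add atoms: none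
Why: SN2 alkylation of the α-sulfonyl carbanion (excess anion suppresses dialkylation); the stereocentre is one carbon away and unchanged, and its descriptor changes from R to S only through the priority change.

**Step 7**
Reactants: 11 tert-butyldimethyl{[(2S)-2-methyl-4-(phenylsulfonyl)butyl]oxy}silane; 7 (2E,6E)-8-bromo-3,7-dimethylocta-2,6-dien-1-yl acetate
Product: 12 (2E,6E,11S)-12-{[tert-butyl(dimethyl)silyl]oxy}-3,7,11-trimethyl-9-(phenylsulfonyl)dodeca-2,6-dien-1-yl acetate (both C9 epimers)
Conditions: 11, n-BuLi (1.0 equiv), THF, −78 °C; cannulated into 7 (1.15 equiv), THF, −78 °C, 1 h; NH4Cl quench at −78 °C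
Reagents that add atoms: none
Why: Sulfone-carbanion alkylation (Julia-type fragment coupling) is far faster at the allylic bromide than attack on the acetate at −78 °C; the new sulfone-bearing centre forms unselectively and is erased in step 8.

**Step 8**
Reactants: 12 the sulfone acetate
Product: 13 (2E,6E,11S)-12-{[tert-butyl(dimethyl)silyl]oxy}-3,7,11-trimethyldodeca-2,6-dien-1-ol
Conditions: 6% Na(Hg) (6 equiv Na), MeOH–THF, −20 °C to rt
Reagents that add atoms: none
Why: Reductive desulfonylation by electron transfer replaces C–SO2Ph by C–H, and the NaOMe formed removes the acetate by transesterification in the same pot; the alkenes and silyl ether are inert.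

**Step 9**
Reactants: 13 (2E,6E,11S)-12-{[tert-butyl(dimethyl)silyl]oxy}-3,7,11-trimethyldodeca-2,6-dien-1-ol
Product: 15 tert-butyl{[(2S,6E,10E)-12-chloro-2,6,10-trimethyldodeca-6,10-dien-1-yl]oxy}dimethylsilane, via allylic methanesulfonate 14 (not isolated)
Conditions: MsCl, 2,4,6-collidine, LiCl, DMF, 0 °C
Reagents that add atoms: lithium chloride, [Li+].[Cl-]
Why: Collington–Meyers chlorination (mesylate, then SN2 by chloride) gives the primary allylic chloride without allylic transposition or loss of E-geometry.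

**Step 10**
Reactants: 16 furan-3-ylmethanol
Product: 17 3-(chloromethyl)furan
Conditions: SOCl2, pyridine, Et2O, 0 °C
Reagents that add atoms: thionyl chloride, O=S(Cl)Cl
Why: Chlorodehydroxylation through the chlorosulfite under pyridine buffering gives the fairly stable 3-furylmethyl chloride without acid damage to the furan.

**Step 11**
Reactants: 17 3-(chloromethyl)furan; 15 tert-butyl{[(2S,6E,10E)-12-chloro-2,6,10-trimethyldodeca-6,10-dien-1-yl]oxy}dimethylsilane
Product: 19 tert-butyl{[(2S,6E,10E)-13-(furan-3-yl)-2,6,10-trimethyltrideca-6,10-dien-1-yl]oxy}dimethylsilane, via (furan-3-ylmethyl)magnesium chloride 18 (not isolated)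
Conditions: 17, Mg turnings, THF, 0 °C to rt (high dilution); then 15, Li2CuCl4 (3 mol %), THF, 0 °C
Reagents that add atoms: none
Why: Copper-catalysed Grignard–allylic chloride coupling (Kochi/Tanis type) substitutes at the primary α-carbon with retention of the E-alkene, as in the classical dendrolasin synthesis.

**Step 12**
Reactants: 19 the silyl ether
Product: 20 (2S,6E,10E)-13-(furan-3-yl)-2,6,10-trimethyltrideca-6,10-dien-1-ol
Conditions: Bu4NF, THF, rt
Reagents that add atoms: none
Why: Fluoride desilylation under non-acidic conditions leaves the furan and trisubstituted alkenes untouched.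

**Step 13**
Reactants: 20 (2S,6E,10E)-13-(furan-3-yl)-2,6,10-trimethyltrideca-6,10-dien-1-ol
Product: 21 (2S,6E,10E)-13-(furan-3-yl)-2,6,10-trimethyltrideca-6,10-dienal
Conditions: Dess–Martin periodinane, CH2Cl2, 0 °C to rt; aqueous Na2S2O3–NaHCO3 work-up; used at once
Reagents that add atoms: none
Why: Dess–Martin oxidation is mild and non-basic, so the α-methyl aldehyde is formed without epimerisation.

**Step 14**
Reactants: 4 3-methyl-4-(prop-2-en-1-yloxy)furan-2(5H)-one; 21 (2S,6E,10E)-13-(furan-3-yl)-2,6,10-trimethyltrideca-6,10-dienal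
Product: 22 (5R)-5-[(1R,2S,6E,10E)-13-(furan-3-yl)-1-hydroxy-2,6,10-trimethyltrideca-6,10-dien-1-yl]-3-methyl-4-(prop-2-en-1-yloxy)furan-2(5H)-one, carried as the 5,6-erythro pair together with its (5S,1′S,2′S) epimer
Conditions: 4 (1.3 equiv), LiN(i-Pr)2 (1.25 equiv), THF, −78 °C, 30 min; 21, −78 °C, 1 h; AcOH quench at −78 °C; chromatography to remove the 5,6-threo pair
Reagents that add atoms: none
Why: Intermolecular vinylogous aldol addition of the tetronate lithium dienolate at C5 (C3 is blocked); C1′ is set mainly by Felkin–Anh addition, the C5/C1′ relationship is not controlled by the open transition state, so the erythro (like) pair is isolated by chromatography; both centres are destroyed in step 15 and only their relative configuration matters.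

**Step 15**
Reactants: 22 the 5,6-erythro aldol pair
Product: 23 (5E)-5-[(2S,6E,10E)-13-(furan-3-yl)-2,6,10-trimethyltrideca-6,10-dien-1-ylidene]-3-methyl-4-(prop-2-en-1-yloxy)furan-2(5H)-one
Conditions: PPh3 (1.5 equiv), DIAD (1.5 equiv), THF, −30 to 0 °C, dark
Reagents that add atoms: none
Why: Mitsunobu-type dehydration: the alkoxyphosphonium group leaves in a concerted anti-periplanar E2 with C5–H, which in the erythro series (as allo-threonine gives the E-dehydroamino acid) puts the side chain cis to C4, i.e. the E-ylidene; the allylic stereocentre is not involved.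

**Step 16**
Reactants: 23 the (5E)-allyl ether
Product: 24 (5E)-5-[(2S,6E,10E)-13-(furan-3-yl)-2,6,10-trimethyltrideca-6,10-dien-1-ylidene]-4-hydroxy-3-methylfuran-2(5H)-one
Conditions: Pd(PPh3)4 (5 mol %), morpholine (5 equiv), THF, rt, dark; cold aqueous citric acid work-up
Reagents that add atoms: none
Why: Tsuji–Trost deallylation: zerovalent palladium ionises the allyl vinylogous ester and morpholine traps the π-allyl unit under neutral conditions that spare the furan, the alkenes, the stereocentre and the E-geometry.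

**Step 17**
Reactants: 24 the (5E)-tetronic acid; 25 octadecanoyl chloride (stearoyl chloride)
Product: 26 (2E)-2-[(2S,6E,10E)-13-(furan-3-yl)-2,6,10-trimethyltrideca-6,10-dien-1-ylidene]-4-methyl-5-oxo-2,5-dihydrofuran-3-yl octadecanoate (target)
Conditions: Et3N (1.5 equiv), CH2Cl2, 0 °C, 30 min, dark
Reagents that add atoms: none
Why: O-acylation of the tetronate anion gives the 4-O-acyl enol ester because C3 is blocked by the methyl group; no stereochemical element is touched.

**Compound list**
1 | ethyl 2-methyl-3-oxobutanoate | CCOC(=O)C(C)C(C)=O | starting material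
2 | ethyl 4-bromo-2-methyl-3-oxobutanoate | CCOC(=O)C(C)C(=O)CBr | intermediate
3 | 4-hydroxy-3-methylfuran-2(5H)-one (3-methyltetronic acid) | CC1=C(O)COC1=O | intermediate
4 | 3-methyl-4-(prop-2-en-1-yloxy)furan-2(5H)-one | C=CCOC1=C(C)C(=O)OC1 | intermediate
5 | geranyl acetate | CC(C)=CCC/C(C)=C/COC(C)=O | starting material
6 | (2E,6E)-8-hydroxy-3,7-dimethylocta-2,6-dien-1-yl acetate | OC/C(C)=C/CC/C(C)=C/COC(C)=O | intermediate
7 | (2E,6E)-8-bromo-3,7-dimethylocta-2,6-dien-1-yl acetate | BrC/C(C)=C/CC/C(C)=C/COC(C)=O | intermediate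
8 | (R)-3-bromo-2-methylpropan-1-ol | OC[C@@H](C)CBr | starting material
9 | [(2R)-3-bromo-2-methylpropoxy](tert-butyl)dimethylsilane | CC(C)(C)[Si](C)(C)OC[C@@H](C)CBr | intermediate
10 | methyl phenyl sulfone | CS(=O)(=O)c1ccccc1 | starting material
11 | tert-butyldimethyl{[(2S)-2-methyl-4-(phenylsulfonyl)butyl]oxy}silane | CC(C)(C)[Si](C)(C)OC[C@@H](C)CCS(=O)(=O)c1ccccc1 | intermediate
12 | (2E,6E,11S)-12-{[tert-butyl(dimethyl)silyl]oxy}-3,7,11-trimethyl-9-(phenylsulfonyl)dodeca-2,6-dien-1-yl acetate (C9 epimers) | CC(C)(C)[Si](C)(C)OC[C@@H](C)CC(C/C(C)=C/CC/C(C)=C/COC(C)=O)S(=O)(=O)c1ccccc1 | intermediate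
13 | (2E,6E,11S)-12-{[tert-butyl(dimethyl)silyl]oxy}-3,7,11-trimethyldodeca-2,6-dien-1-ol | CC(C)(C)[Si](C)(C)OC[C@@H](C)CCC/C(C)=C/CC/C(C)=C/CO | intermediate
14 | (2E,6E,11S)-12-{[tert-butyl(dimethyl)silyl]oxy}-3,7,11-trimethyldodeca-2,6-dien-1-yl methanesulfonate | CC(C)(C)[Si](C)(C)OC[C@@H](C)CCC/C(C)=C/CC/C(C)=C/COS(C)(=O)=O | intermediate
15 | tert-butyl{[(2S,6E,10E)-12-chloro-2,6,10-trimethyldodeca-6,10-dien-1-yl]oxy}dimethylsilane | CC(C)(C)[Si](C)(C)OC[C@@H](C)CCC/C(C)=C/CC/C(C)=C/CCl | intermediate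
16 | furan-3-ylmethanol | OCc1ccoc1 | starting material
17 | 3-(chloromethyl)furan | ClCc1ccoc1 | intermediate
18 | (furan-3-ylmethyl)magnesium chloride | Cl[Mg]Cc1ccoc1 | intermediate
19 | tert-butyl{[(2S,6E,10E)-13-(furan-3-yl)-2,6,10-trimethyltrideca-6,10-dien-1-yl]oxy}dimethylsilane | CC(C)(C)[Si](C)(C)OC[C@@H](C)CCC/C(C)=C/CC/C(C)=C/CCc1ccoc1 | intermediate
20 | (2S,6E,10E)-13-(furan-3-yl)-2,6,10-trimethyltrideca-6,10-dien-1-ol | OC[C@@H](C)CCC/C(C)=C/CC/C(C)=C/CCc1ccoc1 | intermediate
21 | (2S,6E,10E)-13-(furan-3-yl)-2,6,10-trimethyltrideca-6,10-dienal | O=C[C@@H](C)CCC/C(C)=C/CC/C(C)=C/CCc1ccoc1 | intermediate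
22 | (5R)-5-[(1R,2S,6E,10E)-13-(furan-3-yl)-1-hydroxy-2,6,10-trimethyltrideca-6,10-dien-1-yl]-3-methyl-4-(prop-2-en-1-yloxy)furan-2(5H)-one (5,6-erythro; carried with its (5S,1′S,2′S) epimer) | C=CCOC1=C(C)C(=O)O[C@@H]1[C@H](O)[C@@H](C)CCC/C(C)=C/CC/C(C)=C/CCc1ccoc1 | intermediate
23 | (5E)-5-[(2S,6E,10E)-13-(furan-3-yl)-2,6,10-trimethyltrideca-6,10-dien-1-ylidene]-3-methyl-4-(prop-2-en-1-yloxy)furan-2(5H)-one | C=CCOC1=C(C)C(=O)O/C1=C/[C@@H](C)CCC/C(C)=C/CC/C(C)=C/CCc1ccoc1 | intermediate
24 | (5E)-5-[(2S,6E,10E)-13-(furan-3-yl)-2,6,10-trimethyltrideca-6,10-dien-1-ylidene]-4-hydroxy-3-methylfuran-2(5H)-one | OC1=C(C)C(=O)O/C1=C/[C@@H](C)CCC/C(C)=C/CC/C(C)=C/CCc1ccoc1 | intermediate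
25 | octadecanoyl chloride | CCCCCCCCCCCCCCCCCC(=O)Cl | starting material
26 | (2E)-2-[(2S,6E,10E)-13-(furan-3-yl)-2,6,10-trimethyltrideca-6,10-dien-1-ylidene]-4-methyl-5-oxo-2,5-dihydrofuran-3-yl octadecanoate | CCCCCCCCCCCCCCCCCC(=O)OC1=C(C)C(=O)O/C1=C/[C@@H](C)CCC/C(C)=C/CC/C(C)=C/CCc1ccoc1 | target

**Totals**
Total step count: 17. Longest linear sequence: 12 steps (5 → 26 through steps 3, 4, 7, 8, 9, 11, 12, 13, 14, 15, 16, 17).

**Three steps most likely to fail**

Step 14 (aldol). The lithium dienolate usually shows little erythro/threo preference (about 1:1 to 2:1), and the four diastereomers may not separate cleanly. Only the erythro pair leads to the E-alkene. If separation fails, the mixture can be dehydrated as in step 15 and 23 separated from its 5Z isomer, which is a two-compound separation. Fallback that changes the approach: set out from 4 and silylate it (TBSOTf, Et3N, CH2Cl2, 0 °C) to the silyl dienol ether tert-butyldimethyl{[3-methyl-4-(prop-2-en-1-yloxy)furan-2-yl]oxy}silane F1. Then run a fluoride-triggered vinylogous Mukaiyama aldol with 21, using (Bu4N)(Ph3SiF2) in THF at −78 °C. The free dienolate generated this way is known for 2-silyloxyfurans to favour the erythro adduct, whereas Lewis acids favour threo. This comes back to the route at 22.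

Step 15 (anti-dehydration to the strained E-ylidene). The E2 path may leak into an E1cB path that gives the more stable Z-isomer, or into SN2 capture by the hydrazide. Fallback: set out from 22 (any aldol diastereomer behaves alike here) and mesylate it (MsCl, Et3N, CH2Cl2, 0 °C) to the methanesulfonate (5R)-5-[(1R,2S,6E,10E)-13-(furan-3-yl)-1-(methylsulfonyloxy)-2,6,10-trimethyltrideca-6,10-dien-1-yl]-3-methyl-4-(prop-2-en-1-yloxy)furan-2(5H)-one F2. Eliminate with DBU to the stereoconvergent thermodynamic isomer (5Z)-5-[(2S,6E,10E)-13-(furan-3-yl)-2,6,10-trimethyltrideca-6,10-dien-1-ylidene]-3-methyl-4-(prop-2-en-1-yloxy)furan-2(5H)-one F3. Then irradiate (300–350 nm, Pyrex, degassed MeCN) to a Z/E photostationary mixture, isolate the E-isomer by chromatography on AgNO3-doped silica and recycle the Z-isomer. This comes back to the route at 23.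

Step 16 (deallylation). The π-allyl unit can return to C3 to give a 3-allyl-3-methyl dione, and phosphine or palladium hydride species may erode the E-geometry. Fallback: set out from 3 and protect it with MOMCl and i-Pr2NEt (CH2Cl2, 0 °C) as 4-(methoxymethoxy)-3-methylfuran-2(5H)-one F4. Carry this through the same aldol with 21 (LiN(i-Pr)2, THF, −78 °C) to the erythro pair (5R)-5-[(1R,2S,6E,10E)-13-(furan-3-yl)-1-hydroxy-2,6,10-trimethyltrideca-6,10-dien-1-yl]-4-(methoxymethoxy)-3-methylfuran-2(5H)-one F5. Dehydrate with PPh3 and DIAD to (5E)-5-[(2S,6E,10E)-13-(furan-3-yl)-2,6,10-trimethyltrideca-6,10-dien-1-ylidene]-4-(methoxymethoxy)-3-methylfuran-2(5H)-one F6. Cleave the acetal-type enol ether with dilute HCl in THF–H2O at 0 °C, with no palladium or phosphine present. This comes back to the route at 24.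

**Further compounds**
F1 | step 14 | tert-butyldimethyl{[3-methyl-4-(prop-2-en-1-yloxy)furan-2-yl]oxy}silane | Cc1c(OCC=C)coc1O[Si](C)(C)C(C)(C)C
F2 | step 15 | (5R)-5-[(1R,2S,6E,10E)-13-(furan-3-yl)-1-(methylsulfonyloxy)-2,6,10-trimethyltrideca-6,10-dien-1-yl]-3-methyl-4-(prop-2-en-1-yloxy)furan-2(5H)-one | C=CCOC1=C(C)C(=O)O[C@@H]1[C@H](OS(C)(=O)=O)[C@@H](C)CCC/C(C)=C/CC/C(C)=C/CCc1ccoc1
F3 | step 15 | (5Z)-5-[(2S,6E,10E)-13-(furan-3-yl)-2,6,10-trimethyltrideca-6,10-dien-1-ylidene]-3-methyl-4-(prop-2-en-1-yloxy)furan-2(5H)-one | C=CCOC1=C(C)C(=O)O/C1=C\[C@@H](C)CCC/C(C)=C/CC/C(C)=C/CCc1ccoc1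
F4 | step 16 | 4-(methoxymethoxy)-3-methylfuran-2(5H)-one | COCOC1=C(C)C(=O)OC1
F5 | step 16 | (5R)-5-[(1R,2S,6E,10E)-13-(furan-3-yl)-1-hydroxy-2,6,10-trimethyltrideca-6,10-dien-1-yl]-4-(methoxymethoxy)-3-methylfuran-2(5H)-one (5,6-erythro pair) | COCOC1=C(C)C(=O)O[C@@H]1[C@H](O)[C@@H](C)CCC/C(C)=C/CC/C(C)=C/CCc1ccoc1
F6 | step 16 | (5E)-5-[(2S,6E,10E)-13-(furan-3-yl)-2,6,10-trimethyltrideca-6,10-dien-1-ylidene]-4-(methoxymethoxy)-3-methylfuran-2(5H)-one | COCOC1=C(C)C(=O)O/C1=C/[C@@H](C)CCC/C(C)=C/CC/C(C)=C/CCc1ccoc1
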